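**Retrosynthetic overview**

- Structural feature: in the 1,2-dioxane ring (O1–O2–C3–C4–C5–C6) C3 is an O2-bearing carbon at the aldehyde (acetal) oxidation level next to the C4 stereocentre, and O1–O2 ties it to the quaternary C6. The ring can therefore be closed at C3–C4 across a ready-made C6–O1–O2–C3 peroxide tether.
- C3–C4 (ring closure): C3 peroxycarbenium ion from a C6 monoperoxyacetal, attacked by the γ-carbon (C4) of a tethered (Z)-allylsilane, which leaves a vinyl group at C4.
- C6–O1: perhydrolysis with inversion of a (2R)-2-ethyl-2-propynyloxetane, itself made from a (Z)-enynol by Sharpless epoxidation, C2-selective hydride opening and 4-exo closure. The allylsilane comes from a Wittig reaction and the peroxyacetal from acetal exchange.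
- After the ring: vinyl to ethyl (diimide), propynyl to (E)-2-iodopropenyl (hydrozirconation, iodination), C8–C9 by Negishi coupling with the C9–C14 alkylzinc (C10 set by an Evans ethylation).
- Ring order: oxirane, then oxetane (both temporary), then the 1,2-dioxane, the only ring of the target.

Key step: step 13

Remark: atom numbers are those of the target chain (C1 ester carbon to C14; O1 on C6, O2 on C3). The Wittig step is taken to give mainly the (Z)-allylsilane; this double bond is consumed in the key step, so a minor (E) portion is carried along.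

**Route**

Step 1
Reactants: 1 pent-2-yn-1-ol
Product: 3 (2Z)-3-iodopent-2-en-1-ol, via cyclic alkenylalanate 2 (not isolated)
Conditions: NaAlH2(OCH2CH2OCH3)2, THF, 0 °C → rt; EtOAc; then I2, −78 → 0 °C
Reagents that add atoms: iodine, II
Why: Hydroxyl-directed trans-hydroalumination of the propargylic alcohol places aluminium on C3, and iodinolysis of the C–Al bond with retention gives the (Z)-iodoalkene.

Step 2
Reactants: 3 (2Z)-3-iodopent-2-en-1-ol; 4 propyne
Product: 5 (2Z)-3-ethylhex-2-en-4-yn-1-ol
Conditions: propyne (excess), Pd(PPh3)2Cl2 (cat.), CuI (cat.), Et3N, THF, 0 °C → rt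
Reagents that add atoms: none
Why: Sonogashira coupling of an alkenyl iodide keeps the double-bond geometry, so the propynyl group ends up cis to CH2OH.

Step 3
Reactants: 5 (2Z)-3-ethylhex-2-en-4-yn-1-ol
Product: 6 [(2R,3S)-3-ethyl-3-(prop-1-yn-1-yl)oxiran-2-yl]methanol
Conditions: Ti(OiPr)4 (10 mol %), D-(−)-diethyl tartrate (12 mol %), t-BuOOH (2 equiv), 4 Å MS, CH2Cl2, −20 °C
Reagents that add atoms: tert-butyl hydroperoxide, CC(C)(C)OO
Why: Sharpless asymmetric epoxidation of a 3,3-disubstituted allylic alcohol; the D-(−)-tartrate catalyst delivers oxygen to the face that gives the (2R,3S)-epoxide, whose C3 is the future C6.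

Step 4
Reactants: 6 [(2R,3S)-3-ethyl-3-(prop-1-yn-1-yl)oxiran-2-yl]methanol
Product: 7 (3R)-3-ethylhex-4-yne-1,3-diol
Conditions: NaAlH2(OCH2CH2OCH3)2, THF, −20 → 0 °C
Reagents that add atoms: none
Why: Regioselective reductive opening of a 2,3-epoxy alcohol, with hydride delivered from the C1 alkoxyaluminate to C2; the tertiary C–O bond is untouched, so the carbinol configuration is retained, and the low temperature should keep the alkyne from hydroalumination.

Step 5
Reactants: 7 (3R)-3-ethylhex-4-yne-1,3-diol
Product: 9 (2R)-2-ethyl-2-(prop-1-yn-1-yl)oxetane, via primary tosylate 8 (not isolated)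
Conditions: n-BuLi (1 equiv), THF, 0 °C; TsCl (1 equiv); then n-BuLi (1 equiv), 0 → 45 °C
Reagents that add atoms: none
Why: Selective sulfonylation of the primary alkoxide followed by 4-exo-tet Williamson closure by the tertiary alkoxide; the C–O bond at the stereocentre is not broken, so its configuration is retained.

Step 6
Reactants: 9 (2R)-2-ethyl-2-(prop-1-yn-1-yl)oxetane
Product: 10 (3S)-3-ethyl-3-hydroperoxyhex-4-yn-1-ol
Conditions: H2O2 (anhydrous, in Et2O, excess), Me3SiOTf (cat.), Et2O, −78 → −20 °C
Reagents that add atoms: hydrogen peroxide, OO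
Why: Lewis acid-promoted perhydrolysis of a 2,2-disubstituted oxetane, in which H2O2 attacks the activated tertiary carbon opposite the departing ring oxygen, so C6 is inverted to the configuration of the target.

Step 7
Reactants: 10 (3S)-3-ethyl-3-hydroperoxyhex-4-yn-1-ol
Product: 11 (3S)-3-ethyl-3-[(2-methoxypropan-2-yl)peroxy]hex-4-yn-1-ol
Conditions: 2-methoxypropene (1.2 equiv), PPTS (cat.), CH2Cl2, 0 °C; Et3N
Reagents that add atoms: 2-methoxypropene, COC(C)=C
Why: Acid-catalysed addition of the hydroperoxide to the enol ether (peroxyketal protection); the hydroperoxide should add faster than the primary alcohol, and any mixed alkyl ketal is lost on aqueous work-up while the peroxyketal persists; a short reaction time with the weak acid is meant to prevent closure to a 1,2,4-trioxepane.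

Step 8
Reactants: 11 (3S)-3-ethyl-3-[(2-methoxypropan-2-yl)peroxy]hex-4-yn-1-ol
Product: 12 (3S)-3-ethyl-3-[(2-methoxypropan-2-yl)peroxy]hex-4-ynal
Conditions: Dess–Martin periodinane, pyridine, CH2Cl2, 0 °C → rt
Reagents that add atoms: none
Why: Dess–Martin oxidation under buffered, non-basic conditions should leave the acid-labile peroxyketal, the O–O bond and the alkyne intact; the β-peroxy aldehyde is used without storage.

Step 9
Reactants: 13 methyltriphenylphosphonium bromide; 14 (iodomethyl)trimethylsilane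
Product: 16 triphenyl[2-(trimethylsilyl)ethyl]phosphonium iodide, via methylidenetriphenylphosphorane 15 (not isolated)
Conditions: n-BuLi, THF, 0 °C; then Me3SiCH2I, 0 °C → rt; salt filtered off
Reagents that add atoms: none
Why: C-alkylation of the phosphorus ylide by the primary iodide; the salt precipitates, which limits proton transfer and double alkylation.

Step 10
Reactants: 12 (3S)-3-ethyl-3-[(2-methoxypropan-2-yl)peroxy]hex-4-ynal; 16 triphenyl[2-(trimethylsilyl)ethyl]phosphonium iodide
Product: 18 [(2Z,5S)-5-ethyl-5-[(2-methoxypropan-2-yl)peroxy]oct-2-en-6-yn-1-yl]trimethylsilane, via β-silyl ylide 17 (not isolated)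
Conditions: KN(SiMe3)2, THF, 0 °C; then 12, −78 °C → rt
Reagents that add atoms: none
Why: Wittig olefination with a non-stabilised ylide under lithium-free conditions gives mainly the (Z)-alkene; peroxyketals tolerate such ylides, and at −78 °C the aldehyde should be consumed before β-elimination of the peroxide sets in.

Step 11
Reactants: 18 [(2Z,5S)-5-ethyl-5-[(2-methoxypropan-2-yl)peroxy]oct-2-en-6-yn-1-yl]trimethylsilane
Product: 19 [(2Z,5S)-5-ethyl-5-hydroperoxyoct-2-en-6-yn-1-yl]trimethylsilane
Conditions: AcOH/THF/H2O (4:2:1), rt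
Reagents that add atoms: none
Why: Mild acid hydrolysis of the peroxyketal frees the tertiary hydroperoxide; the allylsilane and the O–O bond tolerate aqueous acetic acid.

Step 12
Reactants: 19 [(2Z,5S)-5-ethyl-5-hydroperoxyoct-2-en-6-yn-1-yl]trimethylsilane; 20 methyl 3,3-dimethoxypropanoate
Product: 21 methyl 3-{[(2Z,5S)-5-ethyl-1-(trimethylsilyl)oct-2-en-6-yn-5-yl]peroxy}-3-methoxypropanoate (both epimers at the acetal carbon)
Conditions: 20 (10 equiv), camphorsulfonic acid (cat.), 5 Å MS, CH2Cl2, 0 °C → rt; Et3N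
Reagents that add atoms: none
Why: Acid-catalysed acetal exchange in which the hydroperoxide replaces one methoxy group, driven by excess acetal and uptake of methanol by the sieves; catalytic anhydrous acid should neither protodesilylate the allylsilane nor ionise the product, and both acetal epimers converge on the same cation.

Step 13
Reactants: 21 methyl 3-{[(2Z,5S)-5-ethyl-1-(trimethylsilyl)oct-2-en-6-yn-5-yl]peroxy}-3-methoxypropanoate
Product: 22 methyl 2-[(3S,4S,6S)-4-ethenyl-6-ethyl-6-(prop-1-yn-1-yl)-1,2-dioxan-3-yl]acetate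
Conditions: Me3SiOTf (1.1 equiv), 2,6-di-tert-butyl-4-methylpyridine (0.2 equiv), CH2Cl2, −78 °C
Reagents that add atoms: none
Why: Me3SiOTf removes the methoxy group of 21 to give the (E)-configured C3 peroxycarbenium ion, which is captured by the γ-carbon (C4) of the tethered allylsilane; the β-silyl cation then loses its silyl group to leave the C4 vinyl group (intramolecular Hosomi–Sakurai reaction, SE2'). The closest known reaction type is the Lewis acid-mediated allylation of peroxycarbenium ions generated from monoperoxyacetals, run here within one molecule. The 1,2-dioxane closes by C3–C4 bond formation through a chair, 6-exo-trig with respect to the allylsilane double bond and with the C3=O2 cation bond inside the forming ring. C3 is set by the (E) geometry of the peroxycarbenium ion, which puts the CH2CO2Me arm equatorial; C4 is set by the equatorial placement of the exocyclic alkene carbon, giving 3,4-trans; both are related to the preset C6 by the chair in which the slim propynyl group is axial and the C6 ethyl group equatorial. The step needs ionisation of C3–OMe in preference to C3–OO, which the more basic ether oxygen should secure, and diastereoselection relative to C6, which rests on the difference in steric demand between propynyl and ethyl at low temperature.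

Step 14
Reactants: 22 methyl 2-[(3S,4S,6S)-4-ethenyl-6-ethyl-6-(prop-1-yn-1-yl)-1,2-dioxan-3-yl]acetate
Product: 23 methyl 2-[(3S,4R,6S)-4,6-diethyl-6-(prop-1-yn-1-yl)-1,2-dioxan-3-yl]acetate
Conditions: KO2CN=NCO2K (excess, added in portions), AcOH, MeOH/CH2Cl2, 0 °C → rt
Reagents that add atoms: none
Why: Diimide reduction (concerted syn hydrogen transfer) should reduce the monosubstituted vinyl group much faster than the hindered internal alkyne and does not touch the O–O bond; no stereocentre is affected, and the C4 descriptor changes only through CIP priority.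

Step 15
Reactants: 23 methyl 2-[(3S,4R,6S)-4,6-diethyl-6-(prop-1-yn-1-yl)-1,2-dioxan-3-yl]acetate
Product: 25 methyl 2-[(3S,4R,6S)-4,6-diethyl-6-[(1E)-2-iodoprop-1-en-1-yl]-1,2-dioxan-3-yl]acetate, via alkenylzirconocene chloride 24 (not isolated)
Conditions: Cp2Zr(H)Cl (1.5 equiv), THF, rt; then I2, 0 °C
Reagents that add atoms: iodine, II
Why: Hydrozirconation is a syn addition that places zirconium on the less hindered, methyl-bearing alkyne carbon (C8), and iodinolysis with retention gives the (E)-2-iodopropenyl group.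

Step 16
Reactants: 26 (3E)-hex-3-enoic acid; 27 (4S)-4-benzyl-1,3-oxazolidin-2-one
Product: 29 (4S)-4-benzyl-3-[(3E)-hex-3-enoyl]-1,3-oxazolidin-2-one, via mixed pivalic anhydride 28 (not isolated)
Conditions: PivCl, Et3N, THF, −20 °C; then 27, LiCl, rt
Reagents that add atoms: none
Why: N-acylation of the oxazolidinone through the mixed anhydride under mild conditions, which should leave the β,γ-double bond in place.

Step 17
Reactants: 29 (4S)-4-benzyl-3-[(3E)-hex-3-enoyl]-1,3-oxazolidin-2-one; 30 iodoethane
Product: 32 (4S)-4-benzyl-3-[(2S,3E)-2-ethylhex-3-enoyl]-1,3-oxazolidin-2-one, via sodium dienolate 31 (not isolated)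
Conditions: NaN(SiMe3)2, THF, −78 °C; then EtI (excess), −78 → −30 °C
Reagents that add atoms: none
Why: Evans alkylation in which the chelated (Z)-enolate is ethylated at the α-carbon on the face opposite the benzyl group, setting the (S)-centre that becomes C10; the (E)-alkene stays in the β,γ-position.

Step 18
Reactants: 32 (4S)-4-benzyl-3-[(2S,3E)-2-ethylhex-3-enoyl]-1,3-oxazolidin-2-one
Product: 33 (2S,3E)-2-ethylhex-3-en-1-ol
Conditions: LiBH4, H2O (1 equiv), Et2O, 0 °C
Reagents that add atoms: none
Why: Reductive cleavage of the N-acyl oxazolidinone to the primary alcohol under conditions that should not epimerise the α-centre; the auxiliary is recovered.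

Step 19
Reactants: 33 (2S,3E)-2-ethylhex-3-en-1-ol
Product: 34 (3E,5S)-5-(iodomethyl)hept-3-ene
Conditions: PPh3, I2, imidazole, CH2Cl2, 0 °C → rt
Reagents that add atoms: iodine, II
Why: Appel-type iodination by SN2 at the primary carbon; the adjacent stereocentre is not involved.

Step 20
Reactants: 25 methyl 2-[(3S,4R,6S)-4,6-diethyl-6-[(1E)-2-iodoprop-1-en-1-yl]-1,2-dioxan-3-yl]acetate; 34 (3E,5S)-5-(iodomethyl)hept-3-ene
Product: 36 methyl 2-[(3S,4R,6S)-4,6-diethyl-6-[(1E,4R,5E)-4-ethyl-2-methylocta-1,5-dien-1-yl]-1,2-dioxan-3-yl]acetate, via alkylzinc iodide 35 (not isolated)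
Conditions: 34, Zn dust, LiCl, THF, 40 °C; then 25, Pd(dppf)Cl2 (5 mol %), THF, rt
Reagents that add atoms: none
Why: Negishi coupling, with zinc insertion into the primary C–I bond and palladium-catalysed sp3–sp2 coupling that keeps the (E)-alkenyl geometry and forms C8–C9; the neutral conditions should spare the ester, the peroxide and the base-sensitive C3–H.

**Compound list**

1 | pent-2-yn-1-ol | CCC#CCO | starting material
2 | sodium 3-ethyl-2,2-bis(2-methoxyethoxy)-2,5-dihydro-1,2-oxaalumol-2-uide (cyclic alkenylalanate) | CCC1=CCO[Al-]1(OCCOC)OCCOC.[Na+] | intermediate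
3 | (2Z)-3-iodopent-2-en-1-ol | CC/C(I)=C/CO | intermediate
4 | propyne | CC#C | starting material
5 | (2Z)-3-ethylhex-2-en-4-yn-1-ol | CC/C(C#CC)=C/CO | intermediate
6 | [(2R,3S)-3-ethyl-3-(prop-1-yn-1-yl)oxiran-2-yl]methanol | OC[C@H]1O[C@@]1(CC)C#CC | intermediate
7 | (3R)-3-ethylhex-4-yne-1,3-diol | OCC[C@](O)(CC)C#CC | intermediate
8 | (3R)-3-ethyl-3-hydroxyhex-4-yn-1-yl 4-methylbenzenesulfonate | Cc1ccc(cc1)S(=O)(=O)OCC[C@](O)(CC)C#CC | intermediate
9 | (2R)-2-ethyl-2-(prop-1-yn-1-yl)oxetane | CC#C[C@@]1(CC)CCO1 | intermediate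
10 | (3S)-3-ethyl-3-hydroperoxyhex-4-yn-1-ol | CC#C[C@](CC)(CCO)OO | intermediate
11 | (3S)-3-ethyl-3-[(2-methoxypropan-2-yl)peroxy]hex-4-yn-1-ol | CC#C[C@](CC)(CCO)OOC(C)(C)OC | intermediate
12 | (3S)-3-ethyl-3-[(2-methoxypropan-2-yl)peroxy]hex-4-ynal | CC#C[C@](CC)(CC=O)OOC(C)(C)OC | intermediate
13 | methyltriphenylphosphonium bromide | C[P+](c1ccccc1)(c1ccccc1)c1ccccc1.[Br-] | starting material
14 | (iodomethyl)trimethylsilane | C[Si](C)(C)CI | starting material
15 | methylidenetriphenylphosphorane | C=P(c1ccccc1)(c1ccccc1)c1ccccc1 | intermediate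
16 | triphenyl[2-(trimethylsilyl)ethyl]phosphonium iodide | C[Si](C)(C)CC[P+](c1ccccc1)(c1ccccc1)c1ccccc1.[I-] | intermediate
17 | triphenyl[2-(trimethylsilyl)ethylidene]phosphorane | C[Si](C)(C)CC=P(c1ccccc1)(c1ccccc1)c1ccccc1 | intermediate
18 | [(2Z,5S)-5-ethyl-5-[(2-methoxypropan-2-yl)peroxy]oct-2-en-6-yn-1-yl]trimethylsilane | CC#C[C@](CC)(C/C=C\C[Si](C)(C)C)OOC(C)(C)OC | intermediate
19 | [(2Z,5S)-5-ethyl-5-hydroperoxyoct-2-en-6-yn-1-yl]trimethylsilane | CC#C[C@](CC)(C/C=C\C[Si](C)(C)C)OO | intermediate
20 | methyl 3,3-dimethoxypropanoate | COC(=O)CC(OC)OC | starting material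
21 | methyl 3-{[(2Z,5S)-5-ethyl-1-(trimethylsilyl)oct-2-en-6-yn-5-yl]peroxy}-3-methoxypropanoate (both epimers at the acetal carbon) | CC#C[C@](CC)(C/C=C\C[Si](C)(C)C)OOC(OC)CC(=O)OC | intermediate
22 | methyl 2-[(3S,4S,6S)-4-ethenyl-6-ethyl-6-(prop-1-yn-1-yl)-1,2-dioxan-3-yl]acetate | CC#C[C@]1(CC)C[C@@H](C=C)[C@H](CC(=O)OC)OO1 | intermediate
23 | methyl 2-[(3S,4R,6S)-4,6-diethyl-6-(prop-1-yn-1-yl)-1,2-dioxan-3-yl]acetate | CC#C[C@]1(CC)C[C@@H](CC)[C@H](CC(=O)OC)OO1 | intermediate
24 | methyl 2-[(3S,4R,6S)-6-{(1E)-2-[chlorobis(cyclopentadienyl)zirconio]prop-1-en-1-yl}-4,6-diethyl-1,2-dioxan-3-yl]acetate | C/C(=C\[C@]1(CC)C[C@@H](CC)[C@H](CC(=O)OC)OO1)[Zr](Cl)(C1C=CC=C1)C1C=CC=C1 | intermediate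
25 | methyl 2-[(3S,4R,6S)-4,6-diethyl-6-[(1E)-2-iodoprop-1-en-1-yl]-1,2-dioxan-3-yl]acetate | I/C(C)=C/[C@]1(CC)C[C@@H](CC)[C@H](CC(=O)OC)OO1 | intermediate
26 | (3E)-hex-3-enoic acid | CC/C=C/CC(=O)O | starting material
27 | (4S)-4-benzyl-1,3-oxazolidin-2-one | O=C1N[C@@H](Cc2ccccc2)CO1 | starting material
28 | (3E)-hex-3-enoic pivalic anhydride | CC/C=C/CC(=O)OC(=O)C(C)(C)C | intermediate
29 | (4S)-4-benzyl-3-[(3E)-hex-3-enoyl]-1,3-oxazolidin-2-one | CC/C=C/CC(=O)N1[C@@H](Cc2ccccc2)COC1=O | intermediate
30 | iodoethane | CCI | starting material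
31 | sodium (1Z,3E)-1-[(4S)-4-benzyl-2-oxo-1,3-oxazolidin-3-yl]hexa-1,3-dien-1-olate | CC/C=C/C=C(\[O-])N1[C@@H](Cc2ccccc2)COC1=O.[Na+] | intermediate
32 | (4S)-4-benzyl-3-[(2S,3E)-2-ethylhex-3-enoyl]-1,3-oxazolidin-2-one | CC/C=C/[C@H](CC)C(=O)N1[C@@H](Cc2ccccc2)COC1=O | intermediate
33 | (2S,3E)-2-ethylhex-3-en-1-ol | CC/C=C/[C@H](CC)CO | intermediate
34 | (3E,5S)-5-(iodomethyl)hept-3-ene | CC/C=C/[C@H](CC)CI | intermediate
35 | [(2S,3E)-2-ethylhex-3-en-1-yl]zinc iodide | CC/C=C/[C@H](CC)C[Zn]I | intermediate
36 | methyl 2-[(3S,4R,6S)-4,6-diethyl-6-[(1E,4R,5E)-4-ethyl-2-methylocta-1,5-dien-1-yl]-1,2-dioxan-3-yl]acetate | CC/C=C/[C@H](CC)C/C(C)=C/[C@]1(CC)C[C@@H](CC)[C@H](CC(=O)OC)OO1 | target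

**Step count**

Total: 20 steps. Longest linear sequence: 15 steps (steps 1–8, 10–15 and 20, from pent-2-yn-1-ol).

**Steps most likely to fail**

Step 13 (ring closure). The peroxycarbenium ion may be consumed before it is captured: ionisation of C3–OO instead of C3–OMe, proton loss from C2 towards a β-peroxyacrylate, or protodesilylation. The chair may also fail to tell propynyl from ethyl at C6. The fallback reverses the order of bond formation: C3–C4 is made between two molecules and the ring is closed at O2–C3. It sets out from 19. Silylation (Et3SiCl, imidazole, CH2Cl2) gives triethylsilyl peroxide F1. Hosomi–Sakurai reaction of its allylsilane with acetal 20 (TiCl4 or Me3SiOTf, CH2Cl2, −78 °C) gives β-methoxy ester F2. DBU removes methanol by E1cB elimination to give (E)-enoate F3. Bu4NF then frees hydroperoxy enoate F4, which closes by 6-exo oxa-Michael addition (Et2NH, CF3CH2OH). After chromatographic separation from its C3/C4 isomers the product comes back to the route at 22. This path gives up control of C4 relative to C6.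

Step 6 (perhydrolysis). The activated oxetane may ionise fully to a tertiary propargylic cation, so that attack by H2O2 is no longer invertive and configuration at C6 erodes, or the cation may lose a proton to an enyne. The fallback secures C6 by resolution instead of stereospecific substitution. It sets out from 10 of reduced enantiomeric purity. Acid-catalysed addition (PPTS, CH2Cl2) to (1S,2R)-2-phenylcyclohexyl isopropenyl ether F5, prepared beforehand from commercial (1S,2R)-2-phenylcyclohexanol, gives diastereomeric peroxyketals. The (3S)-diastereomer, peroxyketal F6, is separated by chromatography and hydrolysed (AcOH/THF/H2O), which comes back to the route at 10 as a single enantiomer.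

Step 15 (hydrozirconation). Cp2Zr(H)Cl may reduce the methyl ester or cleave the O–O bond faster than it adds to the hindered internal alkyne. The fallback replaces hydrozirconation by palladium-catalysed hydrostannation. It sets out from 23. Bu3SnH with Pd(PPh3)2Cl2 (cat.) in THF at 0 °C should add syn, with tin on the methyl-bearing alkyne carbon, to give (E)-alkenylstannane F7. I2 (CH2Cl2, 0 °C) exchanges tin for iodine with retention and comes back to the route at 25.

**Further compounds**

F1 | step 13 | triethyl{[(2Z,5S)-5-ethyl-1-(trimethylsilyl)oct-2-en-6-yn-5-yl]peroxy}silane | CC#C[C@](CC)(C/C=C\C[Si](C)(C)C)OO[Si](CC)(CC)CC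
F2 | step 13 | methyl (6S)-4-ethenyl-6-ethyl-3-methoxy-6-[(triethylsilyl)peroxy]non-7-ynoate (mixture at C3 and C4) | CC#C[C@](CC)(CC(C=C)C(OC)CC(=O)OC)OO[Si](CC)(CC)CC
F3 | step 13 | methyl (2E,6S)-4-ethenyl-6-ethyl-6-[(triethylsilyl)peroxy]non-2-en-7-ynoate (mixture at C4) | CC#C[C@](CC)(CC(C=C)/C=C/C(=O)OC)OO[Si](CC)(CC)CC
F4 | step 13 | methyl (2E,6S)-4-ethenyl-6-ethyl-6-hydroperoxynon-2-en-7-ynoate (mixture at C4) | CC#C[C@](CC)(CC(C=C)/C=C/C(=O)OC)OO
F5 | step 6 | (1S,2R)-2-phenylcyclohexyl prop-1-en-2-yl ether | C=C(C)O[C@H]1CCCC[C@@H]1c1ccccc1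
F6 | step 6 | (3S)-3-ethyl-3-[(2-{[(1S,2R)-2-phenylcyclohexyl]oxy}propan-2-yl)peroxy]hex-4-yn-1-ol | CC#C[C@](CC)(CCO)OOC(C)(C)O[C@H]1CCCC[C@@H]1c1ccccc1
F7 | step 15 | methyl 2-[(3S,4R,6S)-4,6-diethyl-6-[(1E)-2-(tributylstannyl)prop-1-en-1-yl]-1,2-dioxan-3-yl]acetate | CCCC[Sn](CCCC)(CCCC)/C(C)=C/[C@]1(CC)C[C@@H](CC)[C@H](CC(=O)OC)OO1
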